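## The problem

The target joins a 4',7-dihydroxyflavan (rings A, B and C) through C4 to C8' of (−)-epiafzelechin (rings D, E and F). C4 is therefore a diarylmethine held between ring A and a ring D carbon that is flanked on both sides by oxygen (O7' and the pyran oxygen O1'). Four stereocenters are needed. C2' and C3' (R,R, cis) lie in ring F and are too remote to bias the upper unit. C4 (S) therefore needs catalyst or auxiliary control. C2 (S) sits 1,3 to C4 in ring C, so the C4 substituent can decide it (2,4-cis, both groups equatorial). Regiochemistry on ring D is a second issue, because C6' and C8' of a 5,7-dioxygenated flavan are both nucleophilic. The free polyphenol is sensitive to oxidants; the benzylic C–O bonds at C2 and C2' ionise in strong acid; and C2' epimerises in base once the ring E phenol is deprotonated. A late oxidant must also spare the benzylic C4'–H2 of ring F and the doubly benzylic C4–H. The enabling feature is that C2 is the benzylic carbon of the para-hydroxyphenyl ring B. Oxidation of that phenol makes C2 the exocyclic carbon of a para-quinone methide, and the ring A oxygen on C8a is placed to add to it and close ring C through O1–C2.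

## Retrosynthesis

**24 to 23.** Only O–benzyl bonds are cut. All spectator oxygens (O5', O7', O4' of ring E, O3' and O7) are carried as benzyl ethers so that one hydrogenolysis ends the route. An ester at O3' would not survive the organolithium, hydroxide and alkoxide steps upstream, so a fifth benzyl ether is used there. The ring B hydroxyl is left free in 23 because it is the handle of the key step.

**23 to 21 (through 22).** The O1–C2 bond is cut. The neighbouring cut at C4–C8' (flavan-4-yl cation plus a nucleophilic flavan-3-ol) gives no control of C4 and poor C6'/C8' discrimination. A cut at C3–C4 would need both stereocenters to be set at once. Opening O1–C2 removes ring C and the C2 stereocenter and leaves the acyclic 1,1,3-triarylpropane 21, which has one new stereocenter (C4) and no oxygen at C2. The forward reaction must oxidise ring B selectively to para-quinone methide 22 and let C4 dictate the configuration of C2.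

**21 to 20 to 18.** Two acetal C–O bonds and the C2 carbonyl are restored. The ring B oxygen and the ring A oxygen on C8a must be unmasked together while the benzyl ethers stay, so both are carried as methoxymethyl (MOM) ethers. These tolerate hydroxide, organolithium, the [RhCl(C2H4)2]2-catalysed addition and alkoxide, and leave under mild acid. The C2 carbonyl of 18 is the handle for building the chain. Its removal must not pass through a C2 cation, which the ring A oxygen would capture and so close ring C before the oxidative step. A carbanionic Wolff–Kishner reduction is therefore required.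

**18 to 11 and 17.** The C4–C4a bond (ring A to C4) is cut as a catalytic asymmetric 1,4-addition. The alternative of adding ring D to a ring A enone would need a 2,6-dialkoxyaryl boron reagent, which protodeboronates and transmetalates poorly. Placing the hindered ring D on the acceptor 11 and transferring the mono-ortho-substituted aryl of 17 is the better pairing. The forward step must set C4 as S under catalyst control.

**11 to 7 and 9.** The C3=C4 double bond is cut as a crossed aldol condensation between the non-enolisable aldehyde 7 and the methyl ketone 9. This supplies C2 and C3 with ring B already attached and needs nothing beyond base.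

**7 to 4 to 3 to 2 to 1.** The C8'–CHO bond is cut back to bromide 4, and the bromine is cut back to perbenzylated 3. Bromination of 5,7-dialkoxyflavans is C8-selective, which settles the ring D regiochemistry before any fragment is attached. Compound 3 comes from the purchased flavan-3-ol 1 by two etherifications, through 2. Both ring F stereocenters are bought.

**17 to 14 to 13 to 12, and 9 to 8.** The C–B bond is cut to bromide 14. Its two oxygens are differentiated by monobenzylation of 4-bromoresorcinol 12 at the hydroxyl para to bromine (13), followed by MOM protection. Ketone 9 is the MOM ether of 8.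

## Roads not taken

**Alternative 1:** The cut runs through ring D itself. A benzannulation between the flavan-4-yl siloxyalkyne A2 and 3-(benzyloxy)cyclobutenone A3 forms C8a'–C8', C7'–C6' and C8a'–C4a' and gives the resorcinol-type phenol A1.

- Forward step: thermal ring opening of A3, [2+2] addition to the alkyne of A2, second ring opening and six-electron closure.
- Merits: the crowded C4–C8' bond is never made by a coupling, because the arene grows around it. C2 and C4 are settled on a small flavan, and no oxidant is used near free phenols.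
- Weak points: rings F and E and both lower stereocenters must still be built on A1, with a regiochemical choice between its two oxygenated positions. Compound 1 supplies all of that at once. A2 must be made as a single 2,4-cis isomer with the alkyne on C4, and both A2 and A3 are sensitive.
- Comparison: this road is better at the hindered C4–C8' junction. The chosen plan answers with the [RhCl(C2H4)2]2/chiral diene catalyst for the hindered 1,4-addition, and is much shorter because the lower half is purchased.

**Alternative 2:** The cut is C4'–C4a' in ring F. A Lewis acid opens the terminal epoxide of aryl ether A5, and C4a' attacks the CH2 carbon to give A4 with the C3' hydroxyl revealed.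

- Merits: the Friedel–Crafts position is forced because C8' is already occupied. C3' comes from an epoxide of defined configuration. The upper unit can be attached while ring D is still symmetrical, which removes the C6'/C8' question.
- Weak points: the benzylic C2'–O bond of A5 can ionise under the same acid, which is why ring E must carry a deactivating ester. Attack at the internal epoxide carbon (5-exo) competes with the desired endo opening. Making A5 requires etherifying a hindered phenol at a secondary benzylic centre with stereocontrol. Ring F of 1 is rebuilt at some length.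
- Comparison: this road has the more certain ring D regiochemistry and no late oxidation. The chosen plan sets against it the known C8 selectivity of bromination and a far shorter lower-half sequence, but it accepts a site-selective oxidation that this road avoids.

**Alternative 3:** O1–C2 and C3–C4 are cut together. A chiral phosphoric acid dehydrates diaryl carbinol A7 to the ring A ortho-quinone methide A9, which adds 4-(benzyloxy)styrene A8 to give cycloadduct A6.

- Merits: this is the most convergent road. Two bonds, ring C and both upper stereocenters arise in one step. A7 is one aryl addition away from an aldehyde of the same type as 7, and A8 is a simple styrene. No deoxygenation, no conjugate addition and no second temporary protecting group are needed. It would be about four steps shorter than the chosen plan.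
- Weak points: A9 carries the di-ortho-substituted, strongly donating ring D on its exocyclic carbon. That makes it a twisted, highly stabilised species outside the range in which phosphoric-acid control of such cycloadditions is established, and a stepwise cationic addition of A8 would erode the cis relationship. C4 and C2 are set in the same event, so a wrong C4 cannot be corrected.
- Comparison: if facial control held, this road would be clearly better in step count. The chosen plan sets against it the separation of the two tasks: C4 is set by the broadly used [RhCl(C2H4)2]2/chiral diene 1,4-addition, and C2 by a reversible closure under the control of C4. Each can be checked and repaired on its own.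

Key step: step 13

Assumption: (−)-epiafzelechin (1) is taken as a purchasable natural product of (2R,3R) configuration.

Assumption: the (R,R) diene ligand is taken to deliver the aryl group to the α-re face of the (E)-enone, as it does with cyclic enones. That face is the re face at C4 of 11 and gives the S centre; the (S,S) ligand would be used if a model enone showed the opposite sense.

## Route

Step 1
Reactants: 1 (−)-epiafzelechin
Product: 2 (2R,3R)-5,7-bis(benzyloxy)-2-[4-(benzyloxy)phenyl]chroman-3-ol
Conditions: BnBr (3.3 equiv), K2CO3, DMF, 0 °C → rt, N2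
Reagents that add atoms: benzyl bromide BrCc1ccccc1
Why: Williamson etherification: K2CO3 ionises the three phenols but not the secondary alcohol, and the mild base and temperature avoid ring-opening epimerisation at C2 of the epi-configured flavan-3-ol.

Step 2
Reactants: 2 (2R,3R)-5,7-bis(benzyloxy)-2-[4-(benzyloxy)phenyl]chroman-3-ol
Product: 3 (2R,3R)-3,5,7-tris(benzyloxy)-2-[4-(benzyloxy)phenyl]chromane
Conditions: NaH, BnBr, Bu4NI (cat.), DMF, 0 °C → rt
Reagents that add atoms: benzyl bromide BrCc1ccccc1
Why: Williamson etherification of the C3 alkoxide; with all phenols capped no quinone methide pathway exists, so C2 and C3 keep their configuration.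

Step 3
Reactants: 3 (2R,3R)-3,5,7-tris(benzyloxy)-2-[4-(benzyloxy)phenyl]chromane
Product: 4 (2R,3R)-3,5,7-tris(benzyloxy)-2-[4-(benzyloxy)phenyl]-8-bromochromane
Conditions: NBS (1.0 equiv), CH2Cl2, −20 → 0 °C, dark
Reagents that add atoms: N-bromosuccinimide O=C1CCC(=O)N1Br
Why: Electrophilic aromatic bromination: in 5,7-dialkoxyflavans C8 is the most nucleophilic position and reacts ahead of C6 and of the mono-alkoxy ring E, as established for benzylated catechins.

Step 4
Reactants: 4 (2R,3R)-3,5,7-tris(benzyloxy)-2-[4-(benzyloxy)phenyl]-8-bromochromane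
Product: 7 (2R,3R)-3,5,7-tris(benzyloxy)-2-[4-(benzyloxy)phenyl]chromane-8-carbaldehyde, via 8-lithio chromane 5 (not isolated), via lithium hemiaminal alkoxide 6 (not isolated)
Conditions: n-BuLi (1.1 equiv), THF, −78 °C; DMF, −78 → 0 °C; aq. NH4Cl
Reagents that add atoms: N,N-dimethylformamide CN(C)C=O
Why: Bromine–lithium exchange at −78 °C gives aryllithium 5, which adds to DMF (Bouveault aldehyde synthesis); adduct 6 collapses to the aldehyde only on aqueous work-up, so no over-addition occurs.

Step 5
Reactants: 8 4'-hydroxyacetophenone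
Product: 9 1-[4-(methoxymethoxy)phenyl]ethan-1-one
Conditions: MOMCl, i-Pr2NEt, CH2Cl2, 0 °C → rt
Reagents that add atoms: chloromethyl methyl ether COCCl
Why: O-alkylation of the phenol with the reactive α-chloro ether gives the base-stable MOM acetal needed for the condensation and the basic steps that follow.

Step 6
Reactants: 7 (2R,3R)-3,5,7-tris(benzyloxy)-2-[4-(benzyloxy)phenyl]chromane-8-carbaldehyde; 9 1-[4-(methoxymethoxy)phenyl]ethan-1-one
Product: 11 (E)-1-[4-(methoxymethoxy)phenyl]-3-{(2R,3R)-3,5,7-tris(benzyloxy)-2-[4-(benzyloxy)phenyl]chroman-8-yl}prop-2-en-1-one, via aldol adduct 10 (not isolated)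
Conditions: KOH (aq.), EtOH/THF, rt → 40 °C
Reagents that add atoms: none
Why: Claisen–Schmidt condensation: 7 cannot enolise, the enolate of 9 adds to it to give aldol 10, and E1cB loss of water gives the conjugated (E)-enone as the thermodynamic isomer; benzyl and MOM ethers are inert to hydroxide.

Step 7
Reactants: 12 4-bromoresorcinol
Product: 13 5-(benzyloxy)-2-bromophenol
Conditions: BnBr (1.0 equiv), K2CO3, acetone, rt → 50 °C
Reagents that add atoms: benzyl bromide BrCc1ccccc1
Why: Williamson etherification under stoichiometric control: the hydroxyl para to bromine is the less hindered and its phenoxide the more nucleophilic, whereas the ortho-bromo phenoxide is inductively stabilised and shielded; one equivalent of benzyl bromide limits dialkylation.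

Step 8
Reactants: 13 5-(benzyloxy)-2-bromophenol
Product: 14 4-(benzyloxy)-1-bromo-2-(methoxymethoxy)benzene
Conditions: MOMCl, i-Pr2NEt, CH2Cl2, 0 °C → rt
Reagents that add atoms: chloromethyl methyl ether COCCl
Why: O-alkylation of the remaining phenol gives the MOM acetal, which is the smallest base-stable group for the oxygen that must later become O1.

Step 9
Reactants: 14 4-(benzyloxy)-1-bromo-2-(methoxymethoxy)benzene
Product: 17 [4-(benzyloxy)-2-(methoxymethoxy)phenyl]boronic acid, via aryllithium 15 (not isolated), via lithium triisopropoxyborate 16 (not isolated)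
Conditions: n-BuLi, THF, −78 °C; B(Oi-Pr)3, −78 °C → rt; aq. NH4Cl
Reagents that add atoms: triisopropyl borate CC(C)OB(OC(C)C)OC(C)C; water O
Why: Bromine–lithium exchange is faster than deprotonation at −78 °C and the ortho MOM oxygen stabilises aryllithium 15; trapping with the borate ester gives ate complex 16, which hydrolyses at near-neutral pH to the boronic acid without loss of the MOM acetal.

Step 10
Reactants: 11 (E)-1-[4-(methoxymethoxy)phenyl]-3-{(2R,3R)-3,5,7-tris(benzyloxy)-2-[4-(benzyloxy)phenyl]chroman-8-yl}prop-2-en-1-one; 17 [4-(benzyloxy)-2-(methoxymethoxy)phenyl]boronic acid (3 equiv)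
Product: 18 (3S)-3-[4-(benzyloxy)-2-(methoxymethoxy)phenyl]-1-[4-(methoxymethoxy)phenyl]-3-{(2R,3R)-3,5,7-tris(benzyloxy)-2-[4-(benzyloxy)phenyl]chroman-8-yl}propan-1-one
Conditions: [RhCl(C2H4)2]2 (3 mol %), (1R,4R)-2,5-diphenylbicyclo[2.2.2]octa-2,5-diene (6.6 mol %), KOH (aq., 0.5 equiv), 1,4-dioxane/H2O, 50 °C
Reagents that add atoms: none
Why: Hayashi–Miyaura asymmetric 1,4-addition: transmetalation gives an aryl–rhodium species on the chiral diene, the (E)-enone inserts through its α-re face (the re face at C4), and hydrolysis of the rhodium enolate releases the ketone with C4 set as S by the catalyst, the remote C2' and C3' centres having little say. Diene ligands are chosen because they keep the rate high with ortho-substituted boronic acids and hindered β-aryl enones, and the excess of 17 covers protodeboronation.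

Step 11
Reactants: 18 (3S)-3-[4-(benzyloxy)-2-(methoxymethoxy)phenyl]-1-[4-(methoxymethoxy)phenyl]-3-{(2R,3R)-3,5,7-tris(benzyloxy)-2-[4-(benzyloxy)phenyl]chroman-8-yl}propan-1-one
Product: 20 (2R,3R)-3,5,7-tris(benzyloxy)-2-[4-(benzyloxy)phenyl]-8-{(1S)-1-[4-(benzyloxy)-2-(methoxymethoxy)phenyl]-3-[4-(methoxymethoxy)phenyl]propyl}chromane, via N-silyl hydrazone 19 (not isolated)
Conditions: 1,2-bis(tert-butyldimethylsilyl)hydrazine, Sc(OTf)3 (1 mol %), CHCl3, 55 °C; then KOt-Bu, t-BuOH, DMSO, rt → 80 °C
Reagents that add atoms: none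
Why: Wolff–Kishner reduction in its N-silyl hydrazone variant: Sc(OTf)3-catalysed condensation gives 19, and alkoxide-induced desilylation, tautomerisation to the diazene and loss of N2 deliver the methylene group. The pathway is carbanionic, so no C2 cation can be captured by the ring A oxygen, and the ethers and the C4 centre (not α to the hydrazone) are untouched.

Step 12
Reactants: 20 (2R,3R)-3,5,7-tris(benzyloxy)-2-[4-(benzyloxy)phenyl]-8-{(1S)-1-[4-(benzyloxy)-2-(methoxymethoxy)phenyl]-3-[4-(methoxymethoxy)phenyl]propyl}chromane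
Product: 21 5-(benzyloxy)-2-{(1S)-3-(4-hydroxyphenyl)-1-[(2R,3R)-3,5,7-tris(benzyloxy)-2-(4-benzyloxyphenyl)chroman-8-yl]propyl}phenol
Conditions: HCl (3 M aq.), MeOH/THF, 40 °C
Reagents that add atoms: none
Why: Acid-catalysed acetal cleavage: aryl MOM ethers are hydrolysed under conditions that leave aryl and alkyl benzyl ethers intact, and methanol captures the methoxymethyl cation as dimethoxymethane before it can alkylate the electron-rich ring D.

Step 13
Reactants: 21 5-(benzyloxy)-2-{(1S)-3-(4-hydroxyphenyl)-1-[(2R,3R)-3,5,7-tris(benzyloxy)-2-(4-benzyloxyphenyl)chroman-8-yl]propyl}phenol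
Product: 23 4-{(2S,4S)-7-(benzyloxy)-4-[(2R,3R)-3,5,7-tris(benzyloxy)-2-(4-benzyloxyphenyl)chroman-8-yl]chroman-2-yl}phenol, via para-quinone methide 22 (not isolated)
Conditions: DDQ (1.05 equiv, slow addition), 1,4-dioxane, 10 °C → rt, N2
Reagents that add atoms: none
Why: DDQ oxidises the only para-alkylphenol (ring B) by two electrons through the phenol–quinone charge-transfer complex, formally removing hydride from C2, to give para-quinone methide 22 and the hydroquinone. The ring A hydroxyl on C8a then adds to the exocyclic C2 in an oxa-1,6-addition that restores the aromaticity of ring B and forms O1–C2. The closest known reaction type is the DDQ-mediated oxidative cyclisation of 1-(2-hydroxyaryl)-3-(4-hydroxyaryl)propanes to 4'-hydroxyflavans. Ring C closes in the 6-exo-trig mode, the attacked double bond between C2 and ring B lying outside the new ring. The new stereocenter C2 is controlled by C4: in the chair-like transition state the quinoid residue on C2 and ring D on C4 both take equatorial positions, which gives the 2,4-cis (2S) isomer. Because the ring B hydroxyl stays free, the addition is reversible under the mildly acidic conditions left by the hydroquinone, so any 2,4-trans isomer can drain to the diequatorial cis product. The step needs site selectivity for ring B over the ring A phenol and over the benzylic C4–H and C4'–H2 positions: ring A has no para-alkyl group, the C4–H bond lies near the planes of ring A and of the di-ortho-substituted ring D and is poorly aligned for hydride loss, and phenol oxidation is much faster than oxidation of benzyl or alkyl aryl ethers. One equivalent of oxidant added slowly limits re-oxidation of the product at C2.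

Step 14
Reactants: 23 4-{(2S,4S)-7-(benzyloxy)-4-[(2R,3R)-3,5,7-tris(benzyloxy)-2-(4-benzyloxyphenyl)chroman-8-yl]chroman-2-yl}phenol
Product: 24 (2S,4S)-2-(4-hydroxyphenyl)-4-[(2R,3R)-3,5,7-trihydroxy-2-(4-hydroxyphenyl)chroman-8-yl]chroman-7-ol
Conditions: H2 (1 atm), Pd(OH)2/C, THF/MeOH, rt
Reagents that add atoms: none
Why: Catalytic hydrogenolysis of the four aryl benzyl ethers and the C3' benzyl ether; the cyclic benzylic C–O bonds at C2 and C2' are known to survive these conditions in flavan-3-ol chemistry, and no stereocenter is touched.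

## Compound list

1 | (−)-epiafzelechin, (2R,3R)-2-(4-hydroxyphenyl)chromane-3,5,7-triol | Oc1cc(O)c2c(c1)O[C@H](c1ccc(O)cc1)[C@H](O)C2 | starting material
2 | (2R,3R)-5,7-bis(benzyloxy)-2-[4-(benzyloxy)phenyl]chroman-3-ol | c1c(OCc2ccccc2)cc(OCc2ccccc2)c2c1O[C@H](c1ccc(OCc3ccccc3)cc1)[C@H](O)C2 | intermediate
3 | (2R,3R)-3,5,7-tris(benzyloxy)-2-[4-(benzyloxy)phenyl]chromane | c1c(OCc2ccccc2)cc(OCc2ccccc2)c2c1O[C@H](c1ccc(OCc3ccccc3)cc1)[C@H](OCc1ccccc1)C2 | intermediate
4 | (2R,3R)-3,5,7-tris(benzyloxy)-2-[4-(benzyloxy)phenyl]-8-bromochromane | Brc1c(OCc2ccccc2)cc(OCc2ccccc2)c2c1O[C@H](c1ccc(OCc3ccccc3)cc1)[C@H](OCc1ccccc1)C2 | intermediate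
5 | [(2R,3R)-3,5,7-tris(benzyloxy)-2-(4-benzyloxyphenyl)chroman-8-yl]lithium | [Li]c1c(OCc2ccccc2)cc(OCc2ccccc2)c2c1O[C@H](c1ccc(OCc3ccccc3)cc1)[C@H](OCc1ccccc1)C2 | intermediate
6 | lithium (dimethylamino)[(2R,3R)-3,5,7-tris(benzyloxy)-2-(4-benzyloxyphenyl)chroman-8-yl]methanolate | [Li+].[O-]C(N(C)C)c1c(OCc2ccccc2)cc(OCc2ccccc2)c2c1O[C@H](c1ccc(OCc3ccccc3)cc1)[C@H](OCc1ccccc1)C2 | intermediate
7 | (2R,3R)-3,5,7-tris(benzyloxy)-2-[4-(benzyloxy)phenyl]chromane-8-carbaldehyde | O=Cc1c(OCc2ccccc2)cc(OCc2ccccc2)c2c1O[C@H](c1ccc(OCc3ccccc3)cc1)[C@H](OCc1ccccc1)C2 | intermediate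
8 | 4'-hydroxyacetophenone | CC(=O)c1ccc(O)cc1 | starting material
9 | 1-[4-(methoxymethoxy)phenyl]ethan-1-one | CC(=O)c1ccc(OCOC)cc1 | intermediate
10 | 3-hydroxy-1-[4-(methoxymethoxy)phenyl]-3-{(2R,3R)-3,5,7-tris(benzyloxy)-2-[4-(benzyloxy)phenyl]chroman-8-yl}propan-1-one (carbinol epimers) | COCOc1ccc(cc1)C(=O)CC(O)c1c(OCc2ccccc2)cc(OCc2ccccc2)c2c1O[C@H](c1ccc(OCc3ccccc3)cc1)[C@H](OCc1ccccc1)C2 | intermediate
11 | (E)-1-[4-(methoxymethoxy)phenyl]-3-{(2R,3R)-3,5,7-tris(benzyloxy)-2-[4-(benzyloxy)phenyl]chroman-8-yl}prop-2-en-1-one | COCOc1ccc(cc1)C(=O)/C=C/c1c(OCc2ccccc2)cc(OCc2ccccc2)c2c1O[C@H](c1ccc(OCc3ccccc3)cc1)[C@H](OCc1ccccc1)C2 | intermediate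
12 | 4-bromoresorcinol (4-bromobenzene-1,3-diol) | Oc1ccc(Br)c(O)c1 | starting material
13 | 5-(benzyloxy)-2-bromophenol | Oc1cc(OCc2ccccc2)ccc1Br | intermediate
14 | 4-(benzyloxy)-1-bromo-2-(methoxymethoxy)benzene | COCOc1cc(OCc2ccccc2)ccc1Br | intermediate
15 | [4-(benzyloxy)-2-(methoxymethoxy)phenyl]lithium | COCOc1cc(OCc2ccccc2)ccc1[Li] | intermediate
16 | lithium [4-(benzyloxy)-2-(methoxymethoxy)phenyl]tri(propan-2-yloxy)borate | [Li+].COCOc1cc(OCc2ccccc2)ccc1[B-](OC(C)C)(OC(C)C)OC(C)C | intermediate
17 | [4-(benzyloxy)-2-(methoxymethoxy)phenyl]boronic acid | COCOc1cc(OCc2ccccc2)ccc1B(O)O | intermediate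
18 | (3S)-3-[4-(benzyloxy)-2-(methoxymethoxy)phenyl]-1-[4-(methoxymethoxy)phenyl]-3-{(2R,3R)-3,5,7-tris(benzyloxy)-2-[4-(benzyloxy)phenyl]chroman-8-yl}propan-1-one | COCOc1ccc(cc1)C(=O)C[C@H](c1c(OCc2ccccc2)cc(OCc2ccccc2)c2c1O[C@H](c1ccc(OCc3ccccc3)cc1)[C@H](OCc1ccccc1)C2)c1ccc(OCc2ccccc2)cc1OCOC | intermediate
19 | N-(tert-butyldimethylsilyl)hydrazone of ketone 18 | COCOc1ccc(cc1)C(=NN[Si](C)(C)C(C)(C)C)C[C@H](c1c(OCc2ccccc2)cc(OCc2ccccc2)c2c1O[C@H](c1ccc(OCc3ccccc3)cc1)[C@H](OCc1ccccc1)C2)c1ccc(OCc2ccccc2)cc1OCOC | intermediate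
20 | (2R,3R)-3,5,7-tris(benzyloxy)-2-[4-(benzyloxy)phenyl]-8-{(1S)-1-[4-(benzyloxy)-2-(methoxymethoxy)phenyl]-3-[4-(methoxymethoxy)phenyl]propyl}chromane | COCOc1ccc(cc1)CC[C@H](c1c(OCc2ccccc2)cc(OCc2ccccc2)c2c1O[C@H](c1ccc(OCc3ccccc3)cc1)[C@H](OCc1ccccc1)C2)c1ccc(OCc2ccccc2)cc1OCOC | intermediate
21 | 5-(benzyloxy)-2-{(1S)-3-(4-hydroxyphenyl)-1-[(2R,3R)-3,5,7-tris(benzyloxy)-2-(4-benzyloxyphenyl)chroman-8-yl]propyl}phenol | Oc1ccc(cc1)CC[C@H](c1c(OCc2ccccc2)cc(OCc2ccccc2)c2c1O[C@H](c1ccc(OCc3ccccc3)cc1)[C@H](OCc1ccccc1)C2)c1ccc(OCc2ccccc2)cc1O | intermediate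
22 | 4-{(3S)-3-[4-(benzyloxy)-2-hydroxyphenyl]-3-[(2R,3R)-3,5,7-tris(benzyloxy)-2-(4-benzyloxyphenyl)chroman-8-yl]propylidene}cyclohexa-2,5-dien-1-one | O=C1C=CC(C=C1)=CC[C@H](c1c(OCc2ccccc2)cc(OCc2ccccc2)c2c1O[C@H](c1ccc(OCc3ccccc3)cc1)[C@H](OCc1ccccc1)C2)c1ccc(OCc2ccccc2)cc1O | intermediate
23 | 4-{(2S,4S)-7-(benzyloxy)-4-[(2R,3R)-3,5,7-tris(benzyloxy)-2-(4-benzyloxyphenyl)chroman-8-yl]chroman-2-yl}phenol | Oc1ccc(cc1)[C@@H]1C[C@H](c2c(OCc3ccccc3)cc(OCc3ccccc3)c3c2O[C@H](c2ccc(OCc4ccccc4)cc2)[C@H](OCc2ccccc2)C3)c2ccc(OCc3ccccc3)cc2O1 | intermediate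
24 | (2S,4S)-2-(4-hydroxyphenyl)-4-[(2R,3R)-3,5,7-trihydroxy-2-(4-hydroxyphenyl)chroman-8-yl]chroman-7-ol (CNP0254623.1) | Oc1ccc([C@@H]2C[C@H](c3c(O)cc(O)c4c3O[C@H](c3ccc(O)cc3)[C@H](O)C4)c3ccc(O)cc3O2)cc1 | target

## Step count and least certain steps

Total: 14 steps. Longest linear sequence: 10 steps (steps 1, 2, 3, 4, 6, 10, 11, 12, 13, 14).

**Step 13 (key step).** Three things may go wrong.
- Oxidation at the wrong site: hydride loss from C4 through the ring A phenol (ortho-quinone methide formation, which would erase the C4 centre), or oxidation of the benzylic C4'–H2 of ring F.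
- Re-oxidation of the product at C2, which still carries a para-hydroxybenzylic hydrogen.
- Slow equilibration, leaving incomplete 2,4-cis selectivity.

Fallback: set out from ketone 18 and close the same O1–C2 bond from an alcohol instead of a C–H bond. Reduction with NaBH4 in MeOH/THF would give carbinol (3S)-3-[4-(benzyloxy)-2-(methoxymethoxy)phenyl]-1-[4-(methoxymethoxy)phenyl]-3-{(2R,3R)-3,5,7-tris(benzyloxy)-2-[4-(benzyloxy)phenyl]chroman-8-yl}propan-1-ol F1 as a pair of C1 epimers. Treatment with HCl in MeOH/THF would then remove both MOM groups and ionise the para-hydroxybenzylic alcohol. The ring A phenol captures the cation (cyclodehydration under thermodynamic control, favouring the 2,4-cis isomer), and the sequence comes back to the route at 23.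

**Step 10.** The twisted β-(2,6-dialkoxyaryl) enone may insert slowly, so that protodeboronation of the electron-rich ortho-alkoxy boronic acid consumes the reagent. Facial discrimination on so hindered an alkene may also be incomplete.

Fallback: set out from aldehyde 7 and use a 4-phenyloxazolidinone auxiliary. Horner–Wadsworth–Emmons olefination (LiCl, i-Pr2NEt, MeCN) with the known phosphonate diethyl {2-oxo-2-[(4R)-2-oxo-4-phenyl-1,3-oxazolidin-3-yl]ethyl}phosphonate F2 would give enoyl imide (4R)-4-phenyl-3-[(2E)-3-{(2R,3R)-3,5,7-tris(benzyloxy)-2-[4-(benzyloxy)phenyl]chroman-8-yl}prop-2-enoyl]-1,3-oxazolidin-2-one F3. The Grignard reagent [4-(benzyloxy)-2-(methoxymethoxy)phenyl]magnesium bromide F4, made from bromide 14 and magnesium, would then add with CuBr·SMe2 to the magnesium-chelated s-cis imide on the face opposite the phenyl group, which gives the (3S) adduct (4R)-3-[(3S)-3-[4-(benzyloxy)-2-(methoxymethoxy)phenyl]-3-{(2R,3R)-3,5,7-tris(benzyloxy)-2-[4-(benzyloxy)phenyl]chroman-8-yl}propanoyl]-4-phenyl-1,3-oxazolidin-2-one F5. Aminolysis with MeNHOMe·HCl and AlMe3 would give the N-methoxy-N-methylamide (3S)-3-[4-(benzyloxy)-2-(methoxymethoxy)phenyl]-N-methoxy-N-methyl-3-{(2R,3R)-3,5,7-tris(benzyloxy)-2-[4-(benzyloxy)phenyl]chroman-8-yl}propanamide F6. Addition of [4-(methoxymethoxy)phenyl]magnesium bromide F7, made from 1-bromo-4-(methoxymethoxy)benzene, comes back to the route at ketone 18.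

**Step 11.** Condensation of the electron-rich aryl ketone with the hydrazine may be incomplete. Prolonged heating in KOt-Bu/DMSO could also cause slow base-mediated epimerisation at the diarylmethine C4.

Fallback: set out from 18 and replace the anionic fragmentation by a hydride reduction under near-neutral conditions. Condensation with 4-methylbenzenesulfonohydrazide (EtOH/THF, 60 °C) would give the tosylhydrazone N'-[(3S)-3-[4-(benzyloxy)-2-(methoxymethoxy)phenyl]-1-[4-(methoxymethoxy)phenyl]-3-{(2R,3R)-3,5,7-tris(benzyloxy)-2-[4-(benzyloxy)phenyl]chroman-8-yl}propylidene]-4-methylbenzenesulfonohydrazide F8. Catecholborane in CHCl3 at 0 °C, followed by NaOAc·3H2O at reflux, would reduce the C=N bond, expel sulfinate and release N2 from the diazene. The sequence comes back to the route at 20.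

**Step 4.** Proton transfer from an ortho benzyloxy CH2 group to the aryllithium (followed by anionic rearrangement), or simple protonation back to the debrominated arene, may compete with formylation.

Fallback: set out from bromide 4 and avoid the organolithium altogether. Palladium-catalysed reductive carbonylation (Pd(OAc)2, di(1-adamantyl)-n-butylphosphine, CO/H2, TMEDA, toluene, 100 °C) would come back to the route at aldehyde 7. This path makes no new compound and is entered below as F0.

## Further compounds

F1 | step 13 | (3S)-3-[4-(benzyloxy)-2-(methoxymethoxy)phenyl]-1-[4-(methoxymethoxy)phenyl]-3-{(2R,3R)-3,5,7-tris(benzyloxy)-2-[4-(benzyloxy)phenyl]chroman-8-yl}propan-1-ol (C1 epimers) | COCOc1ccc(cc1)C(O)C[C@H](c1c(OCc2ccccc2)cc(OCc2ccccc2)c2c1O[C@H](c1ccc(OCc3ccccc3)cc1)[C@H](OCc1ccccc1)C2)c1ccc(OCc2ccccc2)cc1OCOC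
F2 | step 10 | diethyl {2-oxo-2-[(4R)-2-oxo-4-phenyl-1,3-oxazolidin-3-yl]ethyl}phosphonate | CCOP(=O)(OCC)CC(=O)N1[C@H](c2ccccc2)COC1=O
F3 | step 10 | (4R)-4-phenyl-3-[(2E)-3-{(2R,3R)-3,5,7-tris(benzyloxy)-2-[4-(benzyloxy)phenyl]chroman-8-yl}prop-2-enoyl]-1,3-oxazolidin-2-one | O=C(/C=C/c1c(OCc2ccccc2)cc(OCc2ccccc2)c2c1O[C@H](c1ccc(OCc3ccccc3)cc1)[C@H](OCc1ccccc1)C2)N1[C@H](c2ccccc2)COC1=O
F4 | step 10 | [4-(benzyloxy)-2-(methoxymethoxy)phenyl]magnesium bromide | COCOc1cc(OCc2ccccc2)ccc1[Mg]Br
F5 | step 10 | (4R)-3-[(3S)-3-[4-(benzyloxy)-2-(methoxymethoxy)phenyl]-3-{(2R,3R)-3,5,7-tris(benzyloxy)-2-[4-(benzyloxy)phenyl]chroman-8-yl}propanoyl]-4-phenyl-1,3-oxazolidin-2-one | O=C(C[C@H](c1c(OCc2ccccc2)cc(OCc2ccccc2)c2c1O[C@H](c1ccc(OCc3ccccc3)cc1)[C@H](OCc1ccccc1)C2)c1ccc(OCc2ccccc2)cc1OCOC)N1[C@H](c2ccccc2)COC1=O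
F6 | step 10 | (3S)-3-[4-(benzyloxy)-2-(methoxymethoxy)phenyl]-N-methoxy-N-methyl-3-{(2R,3R)-3,5,7-tris(benzyloxy)-2-[4-(benzyloxy)phenyl]chroman-8-yl}propanamide | CON(C)C(=O)C[C@H](c1c(OCc2ccccc2)cc(OCc2ccccc2)c2c1O[C@H](c1ccc(OCc3ccccc3)cc1)[C@H](OCc1ccccc1)C2)c1ccc(OCc2ccccc2)cc1OCOC
F7 | step 10 | [4-(methoxymethoxy)phenyl]magnesium bromide | COCOc1ccc(cc1)[Mg]Br
F8 | step 11 | N'-[(3S)-3-[4-(benzyloxy)-2-(methoxymethoxy)phenyl]-1-[4-(methoxymethoxy)phenyl]-3-{(2R,3R)-3,5,7-tris(benzyloxy)-2-[4-(benzyloxy)phenyl]chroman-8-yl}propylidene]-4-methylbenzenesulfonohydrazide | COCOc1ccc(cc1)C(=NNS(=O)(=O)c1ccc(C)cc1)C[C@H](c1c(OCc2ccccc2)cc(OCc2ccccc2)c2c1O[C@H](c1ccc(OCc3ccccc3)cc1)[C@H](OCc1ccccc1)C2)c1ccc(OCc2ccccc2)cc1OCOC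
F0 | step 4 | none | none
A1 | alternative 1 | 5-(benzyloxy)-2-{(2S,4S)-7-(benzyloxy)-2-[4-(benzyloxy)phenyl]chroman-4-yl}-3-{[tri(propan-2-yl)silyl]oxy}phenol | c6ccccc6COc1ccc([C@@H]2C[C@H](c3c(O[Si](C(C)C)(C(C)C)C(C)C)cc(OCc5ccccc5)cc3O)c3ccc(OCc5ccccc5)cc3O2)cc1
A2 | alternative 1 | (2S,4R)-7-(benzyloxy)-2-[4-(benzyloxy)phenyl]-4-({[tri(propan-2-yl)silyl]oxy}ethynyl)chromane | c6ccccc6COc1ccc([C@@H]2C[C@H](C#CO[Si](C(C)C)(C(C)C)C(C)C)c3ccc(OCc5ccccc5)cc3O2)cc1
A3 | alternative 1 | 3-(benzyloxy)cyclobut-2-en-1-one | O=C1CC(OCc2ccccc2)=C1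
A4 | alternative 2 | 4-[(2R,3R)-5,7-bis(benzyloxy)-8-{(2S,4S)-7-(benzyloxy)-2-[4-(benzyloxy)phenyl]chroman-4-yl}-3-hydroxychroman-2-yl]phenyl 2,2-dimethylpropanoate | c6ccccc6COc1ccc([C@@H]2C[C@H](c3c(OCc5ccccc5)cc(OCc5ccccc5)c4c3O[C@H](c3ccc(OC(=O)C(C)(C)C)cc3)[C@H](O)C4)c3ccc(OCc5ccccc5)cc3O2)cc1
A5 | alternative 2 | 4-[(R)-(3,5-bis(benzyloxy)-2-{(2S,4S)-7-(benzyloxy)-2-[4-(benzyloxy)phenyl]chroman-4-yl}phenoxy)[(2R)-oxiran-2-yl]methyl]phenyl 2,2-dimethylpropanoate | c6ccccc6COc1ccc([C@@H]2C[C@H](c3c(OCc5ccccc5)cc(OCc5ccccc5)cc3O[C@H](c3ccc(OC(=O)C(C)(C)C)cc3)[C@H]4CO4)c3ccc(OCc5ccccc5)cc3O2)cc1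
A6 | alternative 3 | tert-butyl{[(2R,3R)-5,7-bis(benzyloxy)-8-{(2S,4S)-7-(benzyloxy)-2-[4-(benzyloxy)phenyl]chroman-4-yl}-2-[4-(benzyloxy)phenyl]chroman-3-yl]oxy}dimethylsilane | c6ccccc6COc1ccc([C@@H]2C[C@H](c3c(OCc5ccccc5)cc(OCc5ccccc5)c4c3O[C@H](c3ccc(OCc5ccccc5)cc3)[C@H](O[Si](C)(C)C(C)(C)C)C4)c3ccc(OCc5ccccc5)cc3O2)cc1
A7 | alternative 3 | 5-(benzyloxy)-2-{hydroxy[(2R,3R)-5,7-bis(benzyloxy)-2-[4-(benzyloxy)phenyl]-3-{[tert-butyl(dimethyl)silyl]oxy}chroman-8-yl]methyl}phenol (carbinol epimers) | OC(c1ccc(OCc2ccccc2)cc1O)c1c(OCc2ccccc2)cc(OCc2ccccc2)c2c1O[C@H](c1ccc(OCc3ccccc3)cc1)[C@H](O[Si](C)(C)C(C)(C)C)C2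
A8 | alternative 3 | 1-(benzyloxy)-4-ethenylbenzene | C=Cc1ccc(OCc2ccccc2)cc1
A9 | alternative 3 | 3-(benzyloxy)-6-{[(2R,3R)-5,7-bis(benzyloxy)-2-[4-(benzyloxy)phenyl]-3-{[tert-butyl(dimethyl)silyl]oxy}chroman-8-yl]methylidene}cyclohexa-2,4-dien-1-one | O=C1C=C(OCc2ccccc2)C=CC1=Cc1c(OCc2ccccc2)cc(OCc2ccccc2)c2c1O[C@H](c1ccc(OCc3ccccc3)cc1)[C@H](O[Si](C)(C)C(C)(C)C)C2
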